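Locants are the heavy atoms of the target SMILES in order (C1 methyl, C2=C3, C4, C5–O6, C7, C8 methyl, C9, C10–O11, C12, C13 methyl, C14, C15, C16, C17 methyl, C18, C19, C20 with C21/C22, C23 to C27); ring A = C3,4,5,7,9; ring B = the cyclooctene; ring C = C12,14,15,16,24,25; ring D = C16,18,19,20,23,24.
Cuts, in retrosynthetic order: O11–C10 and H–C9 (hydroboration of a C9=C10 bond), C2=C3 (McMurry closure of ring B), C9–C10 (aldol that appends ring A), C16–C17 (methyl by allylic substitution), then C12–C14 and C24–C25 together (Diels–Alder closure of ring C).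
Enabling feature: the C12–C25 edge of ring C carries C10 and C26 trans and C10 is oxygenated, so this edge is an (E)-2-methyl enal dienophile. The opposite edge C14–C15–C16–C24 is fused to ring D and is a 1-vinylcyclohexene diene; an oxygen donor on C14 steers the regiochemistry and is then spent to place the C17 methyl on quaternary C16.
Forward order: ring D is bought, ring C is closed by the intermolecular Diels–Alder reaction, C17 is added, ring A (a bought cyclopentenone) is attached at C9–C10, ring B is closed at C2=C3, and C9/C10 are finished by hydroboration.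
Stereochemistry: C12, C24, C25 (and the temporary C14 center) from the catalyst-controlled endo cycloaddition; C16 by syn-SN2' transfer from C14; C5 from (R)-4-silyloxycyclopentenone and C7 by cuprate addition anti to it; C9 and C10 together by syn hydroboration on the face opposite the C8 and C13 methyl groups.

Key step: step 4

Remark: β denotes the face of the polycycle that carries the C13 methyl group; the C10 carbinol center of 22 to 25 forms without control, is erased at 26 and is therefore left open in those SMILES.

Step 1
Reactants: 1 4,4-dimethylcyclohexanone; 2 diethyl (cyanomethyl)phosphonate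
Product: 3 2-(4,4-dimethylcyclohexylidene)acetonitrile
Conditions: NaH, THF, 0 °C to rt
Reagents that add atoms: none
Why: Horner–Wadsworth–Emmons olefination of the unhindered ketone by the phosphonate carbanion gives the conjugated nitrile, and the symmetric ring leaves no alkene isomerism or stereocenter to control.

Step 2
Reactants: 3 2-(4,4-dimethylcyclohexylidene)acetonitrile
Product: 5 2-(4,4-dimethylcyclohexylidene)acetaldehyde, via aluminated aldimine 4 (not isolated)
Conditions: i-Bu2AlH, PhMe, −78 °C; then aq. HCl, 0 °C
Reagents that add atoms: water, O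
Why: Partial reduction of the nitrile by i-Bu2AlH stops at the N-aluminated aldimine, whose hydrolysis on acidic work-up gives the conjugated aldehyde (nitrile-to-aldehyde reduction) with no stereocenter formed.

Step 3
Reactants: 5 2-(4,4-dimethylcyclohexylidene)acetaldehyde
Product: 6 (E)-1-[2-(triisopropylsilyloxy)ethenyl]-4,4-dimethylcyclohexene (ring D diene)
Conditions: i-Pr3SiOTf, Et3N, Et2O, 0 °C to rt
Reagents that add atoms: triisopropylsilyl trifluoromethanesulfonate, CC(C)[Si](OS(=O)(=O)C(F)(F)F)(C(C)C)C(C)C
Why: Soft enolisation (O-silylation of the s-trans enal followed by γ-deprotonation at an equivalent ring CH2 by Et3N) gives the silyl dienol ether with the E enol-ether geometry and the second double bond inside ring D.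

Step 4
Reactants: 6 ring D diene; 7 ethyl (E)-3-methyl-4-oxobut-2-enoate
Product: 8 cycloadduct (ring C closed; C13 methyl β and C10 formyl α on C12; O14 α; C26 ester β on C25; H24 β; C15=C16)
Conditions: (R)-3,3-diphenyl-1-(2-methylphenyl)tetrahydropyrrolo[1,2-c][1,3,2]oxazaborole from (R)-α,α-diphenylprolinol (20 mol %), Tf2NH (18 mol %), CH2Cl2, −78 °C; Et3N quench
Reagents that add atoms: none
Why: Formyl coordination to the cationic boron lowers the LUMO of 7, and a concerted, asynchronous normal-demand [4+2] follows in which the C24–C25 bond (diene terminus remote from the silyloxy donor to the carbon β to the formyl group) runs ahead of the C12–C14 bond; the closest known reaction type is the oxazaborolidinium-catalysed enantioselective Diels–Alder reaction of 2-substituted enals with silyloxy dienes. Ring C is closed by this intermolecular suprafacial cycloaddition, both new σ-bonds lying in that one six-membered ring, with ring D already attached along C16–C24. C12 and C25 (C10 trans to C26) follow from the E geometry of 7, and C14 and C24 follow from the endo position of the boron-bound formyl group together with the E enol ether and the ring-bound terminus of the diene (O14 and C23 both cis to C10). The absolute sense comes from the catalyst, whose (R) antipode should leave open the face of C12 on which C10, C25 and C13 run counterclockwise when the s-trans enal stacks on a catalyst phenyl ring. The step needs regio-, endo- and facial selectivity: the first is secured by the match of the C14 silyloxy group (largest HOMO coefficient at C24) with the formyl group (largest LUMO coefficient at C25, the ester being the weaker director), the second by Lewis-acid binding at the formyl oxygen only, the third by the chiral cation.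

Step 5
Reactants: 8 cycloadduct
Product: 10 silyloxy lactone (trans-fused γ-lactone O–C10H2/C26=O; 14α-OSi), via hydroxy ester 9 (not isolated)
Conditions: NaBH4, EtOH, 0 °C; then PPTS (cat.), PhMe, 80 °C
Reagents that add atoms: none
Why: Borohydride reduction is chemoselective for the aldehyde over the ester, and the primary alcohol then lactonises onto the trans-disposed equatorial ester (acid-catalysed transesterification) to a trans-fused γ-lactone that masks both functions without touching a stereocenter, C25 being held because its epimer would place C26 1,3-diaxial to O14.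

Step 6
Reactants: 10 silyloxy lactone
Product: 11 hydroxy lactone (14α-OH)
Conditions: Bu4NF, AcOH, THF, 0 °C to rt
Reagents that add atoms: none
Why: Fluoride-induced desilylation frees the C14 allylic alcohol with retention, the acetic acid buffer keeping the medium too weakly basic to enolise the lactone at C25.

Step 7
Reactants: 11 hydroxy lactone; 12 2-(diphenylphosphanyl)benzoic acid
Product: 13 14α-[2-(diphenylphosphanyl)benzoyl]oxy lactone
Conditions: DCC, DMAP (cat.), CH2Cl2, rt
Reagents that add atoms: none
Why: Steglich esterification acylates the hindered secondary alcohol at oxygen, so C14 keeps its configuration and gains the phosphine-bearing benzoate that will act as an internal ligand for copper.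

Step 8
Reactants: 13 phosphanylbenzoate lactone
Product: 14 methyl lactone (C17 methyl α on quaternary C16; C14=C15)
Conditions: MeMgI (slow addition), CuBr·SMe2 (50 mol %), Et2O, rt
Reagents that add atoms: methylmagnesium iodide, C[Mg]I
Why: Copper-mediated directed allylic substitution (syn-SN2'): the methylcopper species bound to the ortho-phosphine is delivered to C16 on the α face of the pseudoaxial C14–O bond while the carboxylate leaves, so the α-oxygen at C14 is traded for the α-methyl at quaternary C16 (trans to H24), the alkene moves to C14=C15, and direct attack at the neopentyl C14 or at the lactone is outrun by the intramolecular delivery.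

Step 9
Reactants: 14 methyl lactone
Product: 15 diol (C10H2OH and C26H2OH)
Conditions: LiAlH4, THF, 0 °C
Reagents that add atoms: none
Why: Hydride reduction of the lactone (LiAlH4 reduction) gives the 1,4-diol without touching the isolated alkene or any stereocenter.

Step 10
Reactants: 15 diol
Product: 16 dialdehyde (C10 and C26 formyl groups)
Conditions: (COCl)2, DMSO, CH2Cl2, −78 °C; Et3N, −78 °C to 0 °C
Reagents that add atoms: none
Why: Swern oxidation converts both primary alcohols into alkoxysulfonium ions before the base is added, so the dialdehyde forms without the lactol-to-lactone over-oxidation of a 1,4-diol, C12 being quaternary and C25 already carrying its formyl group equatorial.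

Step 11
Reactants: 16 dialdehyde; 17 1-(triphenylphosphoranylidene)propan-2-one
Product: 18 enone aldehyde (C10 formyl; (E)-C26=C27–C2(=O)–C1 chain on C25)
Conditions: CH2Cl2, rt
Reagents that add atoms: none
Why: Wittig olefination with the stabilised ylide is slow at the neopentyl C10 aldehyde on quaternary C12 and therefore chemoselective for the C26 aldehyde, giving the (E)-enone that brings in C27, C2 and C1.

Step 12
Reactants: 18 enone aldehyde
Product: 19 keto aldehyde (C10 formyl; 3-oxobutyl chain on C25; ring C saturated)
Conditions: H2 (3 atm), Pd/C, EtOAc, rt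
Reagents that add atoms: none
Why: Heterogeneous catalytic hydrogenation saturates the enone C=C and the cis-disubstituted C14=C15 bond while the aldehyde and ketone carbonyls survive, and no stereocenter is created.

Step 13
Reactants: 20 (R)-4-(tert-butyldimethylsilyloxy)cyclopent-2-en-1-one
Product: 21 silyl enol ether (C3=C9 trimethylsilyl enol ether; C8 methyl on C7 trans to O6 on C5)
Conditions: Me2CuLi (from MeLi and CuI), Me3SiCl, THF, −78 °C; Et3N quench
Reagents that add atoms: lithium dimethylcuprate, [Li+].C[Cu-]C; chlorotrimethylsilane, C[Si](C)(C)Cl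
Why: Conjugate addition of lithium dimethylcuprate takes place anti to the C5 silyloxy group, which sets C7 with the C8 methyl trans to O6, and Me3SiCl traps the enolate regiospecifically as the C3=C9 silyl enol ether.

Step 14
Reactants: 19 keto aldehyde; 21 silyl enol ether
Product: 22 aldol (ring A ketone joined through C9 to C10H(OH); C10 trans to the C8 methyl; C10 epimers)
Conditions: BF3·OEt2, CH2Cl2, −78 °C; aq. NaHCO3
Reagents that add atoms: none
Why: Mukaiyama aldol addition under BF3 activation is selective for the aldehyde over the methyl ketone and avoids the base that would trigger an intramolecular aldol of 19; C9 is attacked anti to the C8 methyl, and the C10 carbinol center is not controlled because it is erased later.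

Step 15
Reactants: 22 aldol
Product: 23 triethylsilyl ether of 22
Conditions: Et3SiOTf, 2,6-lutidine, CH2Cl2, −78 °C
Reagents that add atoms: triethylsilyl trifluoromethanesulfonate, CC[Si](CC)(CC)OS(=O)(=O)C(F)(F)F
Why: Silylation of the aldol hydroxyl (silyl triflate with a hindered base at low temperature, faster at oxygen than enol silylation of the ketones) blocks retro-aldol cleavage and dehydration in the reductive coupling.

Step 16
Reactants: 23 triethylsilyl ether
Product: 24 tetracycle (rings A to D; C2=C3; 5α-OSi(t-Bu)Me2; 10-OSiEt3; 9β-H)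
Conditions: TiCl3(DME)1.5, Zn–Cu, DME, reflux, slow addition at high dilution
Reagents that add atoms: none
Why: Intramolecular McMurry coupling of the ring A ketone (C3) with the methyl ketone (C2) on low-valent titanium (pinacolate formation, then deoxygenation) closes ring B as the tetrasubstituted C2=C3 alkene, whose geometry is dictated by the eight-membered ring and whose formation is helped by the gauche, diequatorial placement of the two chains on ring C.

Step 17
Reactants: 24 tetracycle
Product: 25 C10 alcohol
Conditions: HF·pyridine, pyridine, THF, 0 °C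
Reagents that add atoms: none
Why: Buffered HF cleaves the triethylsilyl ether much faster than the tert-butyldimethylsilyl ether (selective desilylation), releasing only the C10 hydroxyl.

Step 18
Reactants: 25 C10 alcohol
Product: 26 C10 ketone (β,γ-unsaturated)
Conditions: Dess–Martin periodinane, NaHCO3, CH2Cl2, 0 °C to rt
Reagents that add atoms: none
Why: Dess–Martin oxidation under bicarbonate buffer gives the β,γ-unsaturated ketone without moving the C2=C3 bond into conjugation, and the two C10 epimers converge to one compound.

Step 19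
Reactants: 26 C10 ketone
Product: 28 dienyl triflate (C10–OSO2CF3; C9=C10 and C2=C3), via potassium dienolate 27 (not isolated)
Conditions: KN(SiMe3)2, THF, −78 °C; then PhNTf2, −78 °C to 0 °C
Reagents that add atoms: N-phenylbis(trifluoromethanesulfonimide), O=S(=O)(N(c1ccccc1)S(=O)(=O)C(F)(F)F)C(F)(F)F
Why: C9 is the only enolisable position (C12 is quaternary) and is doubly activated, so the amide base gives the dienolate, which is triflated at oxygen (enol triflate formation), turning the wrongly configured C9 and the C10 carbonyl into a C9=C10 bond whose geometry is fixed by ring B.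

Step 20
Reactants: 28 dienyl triflate
Product: 29 diene (C9=C10 with H on C10; C2=C3; 5α-OSi(t-Bu)Me2)
Conditions: Pd(OAc)2 (5 mol %), PPh3, Bu3N, HCO2H, DMF, 60 °C
Reagents that add atoms: none
Why: Palladium-catalysed formate reduction of the enol triflate (oxidative addition, formate exchange, decarboxylation, reductive elimination) replaces the triflate by hydrogen with retention of alkene geometry and gives the ring-fused 1,3-diene.

Step 21
Reactants: 29 diene
Product: 30 dienol (5α-OH)
Conditions: Bu4NF, THF, rt
Reagents that add atoms: none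
Why: Fluoride desilylation frees O6 and removes the bulky silyl group from the α face that the borane must approach in the last step.

Step 22
Reactants: 30 dienol
Product: 32 target CNP0213887.1, via alkylborane 31 (not isolated)
Conditions: BH3·THF, THF, 0 °C to rt; then NaOH, H2O2, 0 °C
Reagents that add atoms: hydrogen peroxide, OO
Why: Hydroboration–oxidation: BH3 adds to the trisubstituted C9=C10 bond in preference to the tetrasubstituted C2=C3 bond, boron going to the less substituted C10 and hydrogen to C9 in a syn fashion from the α face, which is opposite both the C8 methyl next to C9 and the C13 methyl next to C10, and oxidation with retention then gives the 10α-hydroxyl and 9α-hydrogen of the target.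

Compound list
1 | 4,4-dimethylcyclohexan-1-one | CC1(C)CCC(=O)CC1 | starting material
2 | diethyl (cyanomethyl)phosphonate | CCOP(=O)(CC#N)OCC | starting material
3 | 2-(4,4-dimethylcyclohexylidene)acetonitrile | N#CC=C1CCC(C)(C)CC1 | intermediate
4 | N-[bis(2-methylpropyl)alumanyl]-2-(4,4-dimethylcyclohexylidene)ethan-1-imine | CC(C)C[Al](CC(C)C)N=CC=C1CCC(C)(C)CC1 | intermediate (not isolated)
5 | 2-(4,4-dimethylcyclohexylidene)acetaldehyde | O=CC=C1CCC(C)(C)CC1 | intermediate
6 | (E)-{[2-(4,4-dimethylcyclohex-1-en-1-yl)ethenyl]oxy}tri(propan-2-yl)silane (diene C14=C15–C16=C24) | CC(C)[Si](O/C=C/C1=CCC(C)(C)CC1)(C(C)C)C(C)C | intermediate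
7 | ethyl (E)-3-methyl-4-oxobut-2-enoate (C10 formyl and C13 methyl on C12; C26 ester on C25) | CCOC(=O)/C=C(\C)C=O | starting material
8 | cycloadduct, ethyl 2-formyl-2,7,7-trimethyl-3-(triisopropylsilyloxy)-1,2,3,5,6,7,8,8a-octahydronaphthalene-1-carboxylate; C13 methyl β and C10 formyl α on C12, O14 α, C26 ester β and H α on C25, H24 β, C15=C16 | O=C[C@@]1(C)[C@@H](O[Si](C(C)C)(C(C)C)C(C)C)C=C2CCC(C)(C)C[C@H]2[C@@H]1C(=O)OCC | intermediate
9 | hydroxy ester, the C10 primary alcohol of 8 | OC[C@@]1(C)[C@@H](O[Si](C(C)C)(C(C)C)C(C)C)C=C2CCC(C)(C)C[C@H]2[C@@H]1C(=O)OCC | intermediate (not isolated)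
10 | silyloxy lactone; γ-lactone O–C10H2 (α on C12)/C26=O (β on C25) trans-fused to ring C, 14α-OSi(i-Pr)3, C15=C16 | O=C1OC[C@@]2(C)[C@@H](O[Si](C(C)C)(C(C)C)C(C)C)C=C3CCC(C)(C)C[C@H]3[C@@H]21 | intermediate
11 | hydroxy lactone, the 14α-alcohol of 10 | O=C1OC[C@@]2(C)[C@@H](O)C=C3CCC(C)(C)C[C@H]3[C@@H]21 | intermediate
12 | 2-(diphenylphosphanyl)benzoic acid | OC(=O)c1ccccc1P(c1ccccc1)c1ccccc1 | starting material
13 | 14α-[2-(diphenylphosphanyl)benzoyl]oxy lactone | O=C1OC[C@@]2(C)[C@@H](OC(=O)c4ccccc4P(c4ccccc4)c4ccccc4)C=C3CCC(C)(C)C[C@H]3[C@@H]21 | intermediate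
14 | methyl lactone; C17 methyl α on quaternary C16, C14=C15, H24 β, lactone as in 10 | O=C1OC[C@@]2(C)C=C[C@]3(C)CCC(C)(C)C[C@H]3[C@@H]21 | intermediate
15 | diol; C10H2OH (α on C12) and C26H2OH (β on C25) on the ring C/D core of 14 | OC[C@@]1(C)C=C[C@]2(C)CCC(C)(C)C[C@H]2[C@@H]1CO | intermediate
16 | dialdehyde; C10 and C26 formyl groups | O=C[C@@]1(C)C=C[C@]2(C)CCC(C)(C)C[C@H]2[C@@H]1C=O | intermediate
17 | 1-(triphenyl-λ5-phosphanylidene)propan-2-one | CC(=O)C=P(c1ccccc1)(c1ccccc1)c1ccccc1 | starting material
18 | enone aldehyde; C10 formyl, (E)-C26=C27–C2(=O)–C1 chain on C25 | O=C[C@@]1(C)C=C[C@]2(C)CCC(C)(C)C[C@H]2[C@@H]1/C=C/C(C)=O | intermediate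
19 | keto aldehyde; C10 formyl, 3-oxobutyl chain (C26–C27–C2(=O)–C1) on C25, trans-fused ring C/D with 12β- and 16α-methyl groups | O=C[C@@]1(C)CC[C@]2(C)CCC(C)(C)C[C@H]2[C@@H]1CCC(C)=O | intermediate
20 | (R)-4-{[tert-butyl(dimethyl)silyl]oxy}cyclopent-2-en-1-one | O=C1C=C[C@H](O[Si](C)(C)C(C)(C)C)C1 | starting material
21 | tert-butyl(dimethyl){[trans-2-methyl-4-(trimethylsilyloxy)cyclopent-3-en-1-yl]oxy}silane (C3=C9 enol ether; C8 methyl trans to O6) | C[Si](C)(C)OC1=C[C@@H](C)[C@H](O[Si](C)(C)C(C)(C)C)C1 | intermediate
22 | aldol; ring A ketone (C3=O) bonded through C9 to C10H(OH), C10 trans to the C8 methyl, 5α-OSi(t-Bu)Me2, C10 epimers | O=C1C[C@@H](O[Si](C)(C)C(C)(C)C)[C@H](C)[C@H]1C(O)[C@@]2(C)CC[C@]3(C)CCC(C)(C)C[C@H]3[C@@H]2CCC(C)=O | intermediate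
23 | triethylsilyl ether of 22 (C10 epimers) | O=C1C[C@@H](O[Si](C)(C)C(C)(C)C)[C@H](C)[C@H]1C(O[Si](CC)(CC)CC)[C@@]2(C)CC[C@]3(C)CCC(C)(C)C[C@H]3[C@@H]2CCC(C)=O | intermediate
24 | tetracycle; rings A to D with C2=C3, 5α-OSi(t-Bu)Me2, 7β-methyl, 9β-H, 10-OSiEt3 (C10 epimers) | C/C1=C2\C[C@@H](O[Si](C)(C)C(C)(C)C)[C@H](C)[C@H]2C(O[Si](CC)(CC)CC)[C@@]2(C)CC[C@]3(C)CCC(C)(C)C[C@H]3[C@@H]2CC1 | intermediate
25 | C10 alcohol of 24 (C10 epimers) | C/C1=C2\C[C@@H](O[Si](C)(C)C(C)(C)C)[C@H](C)[C@H]2C(O)[C@@]2(C)CC[C@]3(C)CCC(C)(C)C[C@H]3[C@@H]2CC1 | intermediate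
26 | C10 ketone (β,γ-unsaturated; 9β-H) | C/C1=C2\C[C@@H](O[Si](C)(C)C(C)(C)C)[C@H](C)[C@H]2C(=O)[C@@]2(C)CC[C@]3(C)CCC(C)(C)C[C@H]3[C@@H]2CC1 | intermediate
27 | potassium dienolate of 26 (O–C10=C9–C3=C2) | C/C1=C2\C[C@@H](O[Si](C)(C)C(C)(C)C)[C@H](C)/C2=C(\[O-])[C@@]2(C)CC[C@]3(C)CCC(C)(C)C[C@H]3[C@@H]2CC1.[K+] | intermediate (not isolated)
28 | dienyl triflate; C10–OSO2CF3, C9=C10 and C2=C3 | C/C1=C2\C[C@@H](O[Si](C)(C)C(C)(C)C)[C@H](C)/C2=C(\OS(=O)(=O)C(F)(F)F)[C@@]2(C)CC[C@]3(C)CCC(C)(C)C[C@H]3[C@@H]2CC1 | intermediate
29 | diene; C9=C10 (H on C10) and C2=C3, 5α-OSi(t-Bu)Me2 | C/C1=C2\C[C@@H](O[Si](C)(C)C(C)(C)C)[C@H](C)/C2=C/[C@@]2(C)CC[C@]3(C)CCC(C)(C)C[C@H]3[C@@H]2CC1 | intermediate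
30 | dienol, the 5α-alcohol of 29 | C/C1=C2\C[C@@H](O)[C@H](C)/C2=C/[C@@]2(C)CC[C@]3(C)CCC(C)(C)C[C@H]3[C@@H]2CC1 | intermediate
31 | alkylborane; 10α-boryl, 9α-H, O6 as its boron ester | C/C1=C2\C[C@@H](OB)[C@H](C)[C@@H]2[C@@H](B)[C@@]2(C)CC[C@]3(C)CCC(C)(C)C[C@H]3[C@@H]2CC1 | intermediate (not isolated)
32 | CNP0213887.1; (5R,7R,9S,10R,12S,16S,24S,25S) in the locants used here, 5α,10α-diol | C/C1=C2\C[C@@H](O)[C@H](C)[C@@H]2[C@@H](O)[C@@]2(C)CC[C@]3(C)CCC(C)(C)C[C@H]3[C@@H]2CC1 | target

Total step count: 22. Longest linear sequence: 21 steps (steps 1 to 12 and 14 to 22; step 13 is a one-step branch).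

Steps most likely to fail

Step 4. The strongly acidic boron cation may strip the silyl group from the dienol ether or divert it into stepwise conjugate addition, or it may discriminate the two faces of the enal poorly. The fallback moves facial control from the catalyst to a covalently bound auxiliary on an acid-stable acyloxy diene. It sets out from enal 5: O-acylation of its potassium dienolate (KN(SiMe3)2, THF, −78 °C) with (R)-O-methylmandeloyl chloride should give the (E)-dienyl (R)-O-methylmandelate F1. Its BF3·OEt2-promoted Diels–Alder reaction with 7, in which the mandelate aryl group covers one face of the diene, should give the mandelate cycloadduct F2 with the same regio- and endo-selectivity. NaBH4 and then PPTS give the lactone mandelate F3, and methanolysis of the mandelate (K2CO3, MeOH; then PPTS to reclose the lactone) comes back to hydroxy lactone 11. The antipodal acid is taken if the auxiliary proves to shield the other face.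

Step 8. Delivery of methyl to the ring-fusion carbon may be too slow to form the quaternary center, so that undirected anti attack or Grignard addition to the lactone takes over. The fallback lets the C14 hydroxyl direct a cyclopropanation instead of a substitution. It sets out from hydroxy lactone 11: hydroxyl-directed Simmons–Smith cyclopropanation (Et2Zn, CH2I2, CH2Cl2, 0 °C) should add CH2 to C15=C16 on the α face and give the cyclopropyl carbinol F4. Hydrogenolysis (H2, PtO2, AcOH) cleaves the least hindered cyclopropane bond (CH2–C15) and leaves the α-methyl on C16 in the saturated hydroxy lactone F5. Dehydration of the axial C14 alcohol toward C15, the only neighbour with hydrogen (POCl3, pyridine), comes back to methyl lactone 14.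

Step 16. Intermolecular coupling, arrest at the pinacol stage, or loss of the β-silyloxy groups at the temperature needed for deoxygenation may defeat the ring closure. The fallback forms the alkene in two stages at low temperature. It sets out from 23: SmI2-promoted intramolecular pinacol coupling (THF, HMPA, rt) should give the cis-diol F6. 1,1'-Thiocarbonyldiimidazole with DMAP converts it into the cyclic thionocarbonate F7, and Corey–Winter fragmentation with 1,3-dimethyl-2-phenyl-1,3,2-diazaphospholidine at 40 °C comes back to tetracycle 24 by stereospecific syn elimination.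

Further compounds
F1 | step 4 | (E)-2-(4,4-dimethylcyclohex-1-en-1-yl)ethenyl (R)-2-methoxy-2-phenylacetate | CO[C@H](c1ccccc1)C(=O)O/C=C/C1=CCC(C)(C)CC1
F2 | step 4 | mandelate cycloadduct (as 8 with the (R)-O-methylmandelate on O14) | O=C[C@@]1(C)[C@@H](OC(=O)[C@H](OC)c3ccccc3)C=C2CCC(C)(C)C[C@H]2[C@@H]1C(=O)OCC
F3 | step 4 | lactone mandelate (as 10 with the (R)-O-methylmandelate on O14) | O=C1OC[C@@]2(C)[C@@H](OC(=O)[C@H](OC)c4ccccc4)C=C3CCC(C)(C)C[C@H]3[C@@H]21
F4 | step 8 | cyclopropyl carbinol (α-CH2 bridging C15 and C16; 14α-OH) | O=C1OC[C@@]2(C)[C@@H](O)[C@H]4C[C@]43CCC(C)(C)C[C@H]3[C@@H]21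
F5 | step 8 | saturated hydroxy lactone (16α-methyl; 14α-OH) | O=C1OC[C@@]2(C)[C@@H](O)C[C@]3(C)CCC(C)(C)C[C@H]3[C@@H]21
F6 | step 16 | cis-2,3-diol of ring B (pinacol) | C[C@@]1(O)[C@@]2(O)C[C@@H](O[Si](C)(C)C(C)(C)C)[C@H](C)[C@H]2C(O[Si](CC)(CC)CC)[C@@]2(C)CC[C@]3(C)CCC(C)(C)C[C@H]3[C@@H]2CC1
F7 | step 16 | cyclic 2,3-thionocarbonate of F6 | C[C@@]1(OC(=S)O4)[C@@]24C[C@@H](O[Si](C)(C)C(C)(C)C)[C@H](C)[C@H]2C(O[Si](CC)(CC)CC)[C@@]2(C)CC[C@]3(C)CCC(C)(C)C[C@H]3[C@@H]2CC1
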